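**Strategy**

Everything rests on disconnecting C9–C10 (abietane numbering), the bond that joins ring C to the quaternary carbon C10 of ring B. The key step exploits exactly this feature: C10 carries an aryl carbon (C9), methyl C20 and chain carbon C1, and sits next to stereocentre C5. An intramolecular Heck reaction of an ortho-bromoaryl ketone onto a Z-configured C10=C1 alkene closes ring B and sets C10 under control of C5 in one operation. The precursor is an open-chain keto ester: a bromo-isopropyl-trimethoxyphenyl ketone (ring C as its masked quinone) whose C5 carries a benzyl ester (future isopropenyl carbon C4) and the alkenyl chain ending in a silyl-protected C3 alcohol.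

Key step: step 10

Remark: abietane numbering is used throughout (ring C = C8, C9, C11–C14; ring B = C5–C10; C4 = isopropenyl carbon on C5; C1–C3 = propanoate chain; C20 = methyl on C10).
Remark: the aryl group of the cyclisation precursor is 2-bromo-5-isopropyl-3,4,6-trimethoxyphenyl (isopropyl meta to the acyl carbon, between two methoxy groups, as the quinone requires). The boronic acid that delivers the Z alkene has the descriptor E, because methyl outranks boron.
Remark: design choices for the precursor: C4 is a benzyl ester, so the acid is released without base during the hydrogenation; bromine is put on C9 before the second arene (benzyl) is introduced; silver carbonate is the only base in the key step, so the C5–H (alpha to the ester and allylic) is not disturbed.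
Remark: the (S) enantiomer of BINAP in step 9 is assigned by analogy with the usual face selection on (E)-enones; it is an assumption to be verified on the first batch, and the (R) ligand would be used if the sense is reversed.
Remark: silyl ether 9 is taken as a purchased compound.

**Route**

Step 1
Reactants: 1 1,2,4-trimethoxybenzene
Product: 3 2-(2,3,6-trimethoxyphenyl)propan-2-ol, via 2,3,6-trimethoxyphenyllithium 2 (not isolated)
Conditions: n-BuLi (1.1 equiv), THF, 0 °C to rt; acetone, −78 °C to rt; aq. NH4Cl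
Reagents that add atoms: acetone CC(C)=O
Why: Directed ortho-lithiation takes place at the carbon flanked by two methoxy groups (future C13), and 1,2-addition of the aryllithium to acetone gives the tertiary benzylic alcohol.

Step 2
Reactants: 3 2-(2,3,6-trimethoxyphenyl)propan-2-ol
Product: 4 3-isopropyl-1,2,4-trimethoxybenzene
Conditions: Et3SiH (3 equiv), CF3CO2H (10 equiv), CH2Cl2, 0 °C to rt
Reagents that add atoms: none
Why: Ionic hydrogenation: acid ionises the tertiary benzylic alcohol to a cation stabilised by two ortho methoxy groups, and the silane delivers hydride to it.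

Step 3
Reactants: 4 3-isopropyl-1,2,4-trimethoxybenzene; 5 maleic anhydride
Product: 6 (E)-4-(3-isopropyl-2,4,5-trimethoxyphenyl)-4-oxobut-2-enoic acid
Conditions: AlCl3 (2.5 equiv), CH2Cl2, 0 °C to rt; ice/aq. HCl
Reagents that add atoms: none
Why: Friedel–Crafts acylation should occur at C8, the ring carbon para to the C12 and ortho to the C14 methoxy group, and ring opening of the anhydride with equilibration under the Lewis acid gives the trans aroylacrylic acid.

Step 4
Reactants: 6 (E)-4-(3-isopropyl-2,4,5-trimethoxyphenyl)-4-oxobut-2-enoic acid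
Product: 7 (E)-4-(2-bromo-5-isopropyl-3,4,6-trimethoxyphenyl)-4-oxobut-2-enoic acid
Conditions: NBS (1.05 equiv), CF3CO2H/MeCN (1:4), 0 °C to rt, dark
Reagents that add atoms: N-bromosuccinimide O=C1CCC(=O)N1Br
Why: Electrophilic aromatic bromination can only go to C9, the last ring hydrogen (ortho to the C11 methoxy, para to isopropyl), while the electron-poor fumaroyl alkene, which has no enolisable hydrogen, should be inert to NBS under ionic conditions.

Step 5
Reactants: 7 (E)-4-(2-bromo-5-isopropyl-3,4,6-trimethoxyphenyl)-4-oxobut-2-enoic acid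
Product: 8 benzyl (E)-4-(2-bromo-5-isopropyl-3,4,6-trimethoxyphenyl)-4-oxobut-2-enoate
Conditions: BnBr (1.2 equiv), KHCO3 (1.5 equiv), DMF, rt, dark
Reagents that add atoms: benzyl bromide BrCc1ccccc1
Why: SN2 O-alkylation of the carboxylate by benzyl bromide under weakly basic conditions that do not add to the enone.

Step 6
Reactants: 9 3-[(tert-butyldimethylsilyl)oxy]propan-1-ol
Product: 10 3-[(tert-butyldimethylsilyl)oxy]propanal
Conditions: Dess–Martin periodinane (1.2 equiv), CH2Cl2, rt
Reagents that add atoms: none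
Why: Dess–Martin oxidation of the primary alcohol stops at the aldehyde and is neutral enough to avoid beta-elimination of the silyloxy group.

Step 7
Reactants: 10 3-[(tert-butyldimethylsilyl)oxy]propanal
Product: 11 (Z)-tert-butyl[(4-iodopent-3-en-1-yl)oxy]dimethylsilane
Conditions: [Ph3PCH2CH3]I (1.4 equiv), n-BuLi, THF, rt; I2, −78 °C; NaHMDS, −20 °C; then 10, −78 to −20 °C
Reagents that add atoms: ethyltriphenylphosphonium iodide CC[P+](c1ccccc1)(c1ccccc1)c1ccccc1.[I-]; iodine II
Why: Stork–Zhao olefination: the alpha-iodo ylide reacts under kinetic control to favour the Z iodoalkene (iodine cis to the chain), which fixes the later C10=C1 geometry and brings in C10 and C20.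

Step 8
Reactants: 11 (Z)-tert-butyl[(4-iodopent-3-en-1-yl)oxy]dimethylsilane
Product: 14 [(E)-5-[(tert-butyldimethylsilyl)oxy]pent-2-en-2-yl]boronic acid, via alkenyllithium 12 (not isolated), via lithium alkenyltriisopropoxyborate 13 (not isolated)
Conditions: t-BuLi (2.1 equiv), Et2O, −78 °C; B(OiPr)3 (1.5 equiv), −78 °C to rt; aq. NH4Cl
Reagents that add atoms: triisopropyl borate CC(C)OB(OC(C)C)OC(C)C; water O
Why: Iodine–lithium exchange proceeds with retention of alkene geometry, and borylation of the alkenyllithium followed by mild hydrolysis gives the boronic acid with boron cis to the chain.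

Step 9
Reactants: 8 benzyl (E)-4-(2-bromo-5-isopropyl-3,4,6-trimethoxyphenyl)-4-oxobut-2-enoate; 14 [(E)-5-[(tert-butyldimethylsilyl)oxy]pent-2-en-2-yl]boronic acid
Product: 15 benzyl (2R,3Z)-2-[2-(2-bromo-5-isopropyl-3,4,6-trimethoxyphenyl)-2-oxoethyl]-6-[(tert-butyldimethylsilyl)oxy]-3-methylhex-3-enoate
Conditions: [Rh(OH)((S)-BINAP)]2 (1.5 mol %), 14 (2 equiv), 1,4-dioxane/H2O (10:1), 35 °C
Reagents that add atoms: none
Why: Hayashi–Miyaura conjugate addition: the alkenylrhodium formed by transmetalation adds with retention of alkene geometry to the enone carbon beta to the ketone (alpha to the ester), the BINAP ligand selects the enone face and so sets C5 (R), and the base-free hydroxo catalyst spares both the new alpha-alkenyl ester centre and the aryl bromide.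

Step 10
Reactants: 15 benzyl (2R,3Z)-2-[2-(2-bromo-5-isopropyl-3,4,6-trimethoxyphenyl)-2-oxoethyl]-6-[(tert-butyldimethylsilyl)oxy]-3-methylhex-3-enoate
Product: 16 benzyl (1S,2R)-1-[(E)-3-[(tert-butyldimethylsilyl)oxy]prop-1-en-1-yl]-6-isopropyl-5,7,8-trimethoxy-1-methyl-4-oxo-1,2,3,4-tetrahydronaphthalene-2-carboxylate
Conditions: Pd(OAc)2 (10 mol %), PPh3 (30 mol %), Ag2CO3 (2 equiv), MeCN, 80 °C, degassed
Reagents that add atoms: none
Why: Zerovalent palladium inserts into the ketone-activated C9–Br bond, the aryl group adds syn across the C10=C1 alkene and palladium leaves by syn beta-hydride elimination from C2, the only side open because C10 bears no hydrogen; this is an intramolecular Mizoroki–Heck reaction of the kind long used to build benzylic quaternary carbons. Ring B closes 6-exo-trig (C9 onto C10), which the short ketone tether favours over 7-endo attack at C1. The new stereocentre C10 is set by C5: on the Z alkene C2 lies cis to C5, so A(1,3) strain holds C5–H in the alkene plane, puts tether carbon C6 and the benzyl ester on opposite faces and lets the aryl group arrive only from the C6 face, which gives methyl axial and C1 equatorial, trans to the ester (1S,2R). The step needs facial selectivity, exo regioselectivity and an intact C5–H; these are secured by the Z geometry, the six-membered transition state and silver carbonate, a weak base that also removes bromide and curbs hydride re-addition along the chain toward the silyl ether. Keeping C4 as an ester leaves C10=C1 as the only alkene that can insert.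

Step 11
Reactants: 16 benzyl (1S,2R)-1-[(E)-3-[(tert-butyldimethylsilyl)oxy]prop-1-en-1-yl]-6-isopropyl-5,7,8-trimethoxy-1-methyl-4-oxo-1,2,3,4-tetrahydronaphthalene-2-carboxylate
Product: 17 (1S,2R)-1-[3-[(tert-butyldimethylsilyl)oxy]propyl]-6-isopropyl-5,7,8-trimethoxy-1-methyl-4-oxo-1,2,3,4-tetrahydronaphthalene-2-carboxylic acid
Conditions: H2 (1 atm), 10% Pd/C, EtOAc, rt
Reagents that add atoms: none
Why: Heterogeneous catalytic hydrogenation saturates the C1=C2 alkene and hydrogenolyses the benzyl ester in one operation without base, so C5 is untouched, and the electron-rich aryl ketone and the silyl ether should survive in ethyl acetate.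

Step 12
Reactants: 17 (1S,2R)-1-[3-[(tert-butyldimethylsilyl)oxy]propyl]-6-isopropyl-5,7,8-trimethoxy-1-methyl-4-oxo-1,2,3,4-tetrahydronaphthalene-2-carboxylic acid
Product: 19 (3R,4S)-3-acetyl-4-[3-[(tert-butyldimethylsilyl)oxy]propyl]-7-isopropyl-5,6,8-trimethoxy-4-methyl-3,4-dihydronaphthalen-1(2H)-one, via acid chloride 18 (not isolated)
Conditions: 1-chloro-N,N,2-trimethylprop-1-en-1-amine (1.2 equiv), CH2Cl2, 0 °C to rt; then Me2CuLi (3 equiv, from CuI and MeLi), Et2O, −78 °C; aq. NH4Cl
Reagents that add atoms: lithium dimethylcuprate [Li+].C[Cu-]C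
Why: The chloroenamine forms the acid chloride under neutral conditions (no ketene, no epimerisation at C5), and organocuprate acylation stops at the methyl ketone and leaves the C7 aryl ketone alone at −78 °C.

Step 13
Reactants: 19 (3R,4S)-3-acetyl-4-[3-[(tert-butyldimethylsilyl)oxy]propyl]-7-isopropyl-5,6,8-trimethoxy-4-methyl-3,4-dihydronaphthalen-1(2H)-one
Product: 20 (3S,4S)-4-[3-[(tert-butyldimethylsilyl)oxy]propyl]-7-isopropyl-5,6,8-trimethoxy-4-methyl-3-(prop-1-en-2-yl)-3,4-dihydronaphthalen-1(2H)-one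
Conditions: Ph3PCH3Br (3 equiv), KOtBu (2.8 equiv), THF, 0 °C to rt
Reagents that add atoms: methyltriphenylphosphonium bromide C[P+](c1ccccc1)(c1ccccc1)c1ccccc1.[Br-]
Why: Wittig methylenation should select the aliphatic C4 methyl ketone, because the C7 ketone is a vinylogous ester of the C12 and C14 methoxy groups, is shielded by the peri C14 methoxy and is reversibly masked as its enolate by the basic ylide; no ester is present yet, so no Claisen-type closure can compete.

Step 14
Reactants: 20 (3S,4S)-4-[3-[(tert-butyldimethylsilyl)oxy]propyl]-7-isopropyl-5,6,8-trimethoxy-4-methyl-3-(prop-1-en-2-yl)-3,4-dihydronaphthalen-1(2H)-one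
Product: 21 (3S,4S)-4-(3-hydroxypropyl)-7-isopropyl-5,6,8-trimethoxy-4-methyl-3-(prop-1-en-2-yl)-3,4-dihydronaphthalen-1(2H)-one
Conditions: HF·pyridine, THF/pyridine, 0 °C to rt
Reagents that add atoms: none
Why: Fluoride-driven desilylation (Si–F bond formation) under buffered conditions leaves the isopropenyl group and the ketone untouched.

Step 15
Reactants: 21 (3S,4S)-4-(3-hydroxypropyl)-7-isopropyl-5,6,8-trimethoxy-4-methyl-3-(prop-1-en-2-yl)-3,4-dihydronaphthalen-1(2H)-one
Product: 23 3-[(1S,2S)-6-isopropyl-5,7,8-trimethoxy-1-methyl-4-oxo-2-(prop-1-en-2-yl)-1,2,3,4-tetrahydronaphthalen-1-yl]propanoic acid, via aldehyde 22 (not isolated)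
Conditions: TEMPO (0.2 equiv), PhI(OAc)2 (2.5 equiv), MeCN/H2O (1:1), rt
Reagents that add atoms: water O
Why: Oxoammonium (TEMPO) oxidation takes the primary alcohol to the aldehyde and, through its hydrate, to the acid, and this oxidant does not attack alkenes or aryl methyl ethers.

Step 16
Reactants: 23 3-[(1S,2S)-6-isopropyl-5,7,8-trimethoxy-1-methyl-4-oxo-2-(prop-1-en-2-yl)-1,2,3,4-tetrahydronaphthalen-1-yl]propanoic acid
Product: 24 methyl 3-[(1S,2S)-6-isopropyl-5,7,8-trimethoxy-1-methyl-4-oxo-2-(prop-1-en-2-yl)-1,2,3,4-tetrahydronaphthalen-1-yl]propanoate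
Conditions: Me3SiCHN2 (1.5 equiv), toluene/MeOH (4:1), 0 °C to rt
Reagents that add atoms: (trimethylsilyl)diazomethane C[Si](C)(C)C=[N+]=[N-]
Why: Diazoalkane esterification (protonation of the diazo carbon, then SN2 by the carboxylate) is neutral and specific for the carboxylic acid.

Step 17
Reactants: 24 methyl 3-[(1S,2S)-6-isopropyl-5,7,8-trimethoxy-1-methyl-4-oxo-2-(prop-1-en-2-yl)-1,2,3,4-tetrahydronaphthalen-1-yl]propanoate
Product: 25 methyl 3-[(1S,2S)-6-isopropyl-7-methoxy-1-methyl-4,5,8-trioxo-2-(prop-1-en-2-yl)-1,2,3,4,5,8-hexahydronaphthalen-1-yl]propanoate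
Conditions: (NH4)2Ce(NO3)6 (2.5 equiv), MeCN/H2O (2:1), 0 °C
Reagents that add atoms: water O
Why: Oxidative demethylation by single-electron transfer to tetravalent cerium converts the para-related C11/C14 dimethoxy pair into the para-quinone and leaves the C12 methoxy as a vinylogous ester; it is fast at 0 °C, so the isopropenyl group should not be attacked.

Step 18
Reactants: 25 methyl 3-[(1S,2S)-6-isopropyl-7-methoxy-1-methyl-4,5,8-trioxo-2-(prop-1-en-2-yl)-1,2,3,4,5,8-hexahydronaphthalen-1-yl]propanoate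
Product: 27 methyl 3-[(1S,2S)-7-hydroxy-6-isopropyl-1-methyl-4,5,8-trioxo-2-(prop-1-en-2-yl)-1,2,3,4,5,8-hexahydronaphthalen-1-yl]propanoate, via dichloroboryl ether 26 (not isolated)
Conditions: BCl3 (2.5 equiv), CH2Cl2, −78 to −40 °C; then H2O
Reagents that add atoms: none
Why: Chelation-assisted Lewis-acid ether cleavage: boron bridges the C11 carbonyl and the C12 methoxy oxygen and chloride removes the methyl group by SN2, which selects the vinylogous ester over the aliphatic methyl ester, and hydrolysis of the boron enolate gives the hydroxyquinone.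

**Compound list**

1 | 1,2,4-trimethoxybenzene | COc1ccc(OC)c(OC)c1 | starting material
2 | (2,3,6-trimethoxyphenyl)lithium | [Li]c1c(OC)ccc(OC)c1OC | intermediate
3 | 2-(2,3,6-trimethoxyphenyl)propan-2-ol | CC(C)(O)c1c(OC)ccc(OC)c1OC | intermediate
4 | 3-isopropyl-1,2,4-trimethoxybenzene | CC(C)c1c(OC)ccc(OC)c1OC | intermediate
5 | maleic anhydride | O=C1OC(=O)C=C1 | starting material
6 | (E)-4-(3-isopropyl-2,4,5-trimethoxyphenyl)-4-oxobut-2-enoic acid | CC(C)c1c(OC)c(OC)cc(C(=O)/C=C/C(=O)O)c1OC | intermediate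
7 | (E)-4-(2-bromo-5-isopropyl-3,4,6-trimethoxyphenyl)-4-oxobut-2-enoic acid | CC(C)c1c(OC)c(OC)c(Br)c(C(=O)/C=C/C(=O)O)c1OC | intermediate
8 | benzyl (E)-4-(2-bromo-5-isopropyl-3,4,6-trimethoxyphenyl)-4-oxobut-2-enoate | CC(C)c1c(OC)c(OC)c(Br)c(C(=O)/C=C/C(=O)OCc2ccccc2)c1OC | intermediate
9 | 3-[(tert-butyldimethylsilyl)oxy]propan-1-ol | CC(C)(C)[Si](C)(C)OCCCO | starting material
10 | 3-[(tert-butyldimethylsilyl)oxy]propanal | CC(C)(C)[Si](C)(C)OCCC=O | intermediate
11 | (Z)-tert-butyl[(4-iodopent-3-en-1-yl)oxy]dimethylsilane (iodine cis to the chain) | C/C(I)=C/CCO[Si](C)(C)C(C)(C)C | intermediate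
12 | [(E)-5-[(tert-butyldimethylsilyl)oxy]pent-2-en-2-yl]lithium (lithium cis to the chain) | C/C([Li])=C/CCO[Si](C)(C)C(C)(C)C | intermediate
13 | lithium [(E)-5-[(tert-butyldimethylsilyl)oxy]pent-2-en-2-yl]triisopropoxyborate | [Li+].C/C(=C/CCO[Si](C)(C)C(C)(C)C)[B-](OC(C)C)(OC(C)C)OC(C)C | intermediate
14 | [(E)-5-[(tert-butyldimethylsilyl)oxy]pent-2-en-2-yl]boronic acid (boron cis to the chain) | C/C(B(O)O)=C/CCO[Si](C)(C)C(C)(C)C | intermediate
15 | benzyl (2R,3Z)-2-[2-(2-bromo-5-isopropyl-3,4,6-trimethoxyphenyl)-2-oxoethyl]-6-[(tert-butyldimethylsilyl)oxy]-3-methylhex-3-enoate | CC(C)c1c(OC)c(OC)c(Br)c(c1OC)C(=O)C[C@@H](C(=O)OCc1ccccc1)/C(C)=C\CCO[Si](C)(C)C(C)(C)C | intermediate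
16 | benzyl (1S,2R)-1-[(E)-3-[(tert-butyldimethylsilyl)oxy]prop-1-en-1-yl]-6-isopropyl-5,7,8-trimethoxy-1-methyl-4-oxo-1,2,3,4-tetrahydronaphthalene-2-carboxylate | CC(C)c1c(OC)c(OC)c2c(c1OC)C(=O)C[C@@H](C(=O)OCc1ccccc1)[C@]2(C)/C=C/CO[Si](C)(C)C(C)(C)C | intermediate
17 | (1S,2R)-1-[3-[(tert-butyldimethylsilyl)oxy]propyl]-6-isopropyl-5,7,8-trimethoxy-1-methyl-4-oxo-1,2,3,4-tetrahydronaphthalene-2-carboxylic acid | CC(C)c1c(OC)c(OC)c2c(c1OC)C(=O)C[C@@H](C(=O)O)[C@]2(C)CCCO[Si](C)(C)C(C)(C)C | intermediate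
18 | (1S,2R)-1-[3-[(tert-butyldimethylsilyl)oxy]propyl]-6-isopropyl-5,7,8-trimethoxy-1-methyl-4-oxo-1,2,3,4-tetrahydronaphthalene-2-carbonyl chloride | CC(C)c1c(OC)c(OC)c2c(c1OC)C(=O)C[C@@H](C(=O)Cl)[C@]2(C)CCCO[Si](C)(C)C(C)(C)C | intermediate
19 | (3R,4S)-3-acetyl-4-[3-[(tert-butyldimethylsilyl)oxy]propyl]-7-isopropyl-5,6,8-trimethoxy-4-methyl-3,4-dihydronaphthalen-1(2H)-one | CC(C)c1c(OC)c(OC)c2c(c1OC)C(=O)C[C@@H](C(C)=O)[C@]2(C)CCCO[Si](C)(C)C(C)(C)C | intermediate
20 | (3S,4S)-4-[3-[(tert-butyldimethylsilyl)oxy]propyl]-7-isopropyl-5,6,8-trimethoxy-4-methyl-3-(prop-1-en-2-yl)-3,4-dihydronaphthalen-1(2H)-one | C=C(C)[C@@H]1CC(=O)c2c(OC)c(C(C)C)c(OC)c(OC)c2[C@@]1(C)CCCO[Si](C)(C)C(C)(C)C | intermediate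
21 | (3S,4S)-4-(3-hydroxypropyl)-7-isopropyl-5,6,8-trimethoxy-4-methyl-3-(prop-1-en-2-yl)-3,4-dihydronaphthalen-1(2H)-one | C=C(C)[C@@H]1CC(=O)c2c(OC)c(C(C)C)c(OC)c(OC)c2[C@@]1(C)CCCO | intermediate
22 | 3-[(1S,2S)-6-isopropyl-5,7,8-trimethoxy-1-methyl-4-oxo-2-(prop-1-en-2-yl)-1,2,3,4-tetrahydronaphthalen-1-yl]propanal | C=C(C)[C@@H]1CC(=O)c2c(OC)c(C(C)C)c(OC)c(OC)c2[C@@]1(C)CCC=O | intermediate
23 | 3-[(1S,2S)-6-isopropyl-5,7,8-trimethoxy-1-methyl-4-oxo-2-(prop-1-en-2-yl)-1,2,3,4-tetrahydronaphthalen-1-yl]propanoic acid | C=C(C)[C@@H]1CC(=O)c2c(OC)c(C(C)C)c(OC)c(OC)c2[C@@]1(C)CCC(=O)O | intermediate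
24 | methyl 3-[(1S,2S)-6-isopropyl-5,7,8-trimethoxy-1-methyl-4-oxo-2-(prop-1-en-2-yl)-1,2,3,4-tetrahydronaphthalen-1-yl]propanoate | C=C(C)[C@@H]1CC(=O)c2c(OC)c(C(C)C)c(OC)c(OC)c2[C@@]1(C)CCC(=O)OC | intermediate
25 | methyl 3-[(1S,2S)-6-isopropyl-7-methoxy-1-methyl-4,5,8-trioxo-2-(prop-1-en-2-yl)-1,2,3,4,5,8-hexahydronaphthalen-1-yl]propanoate | C=C(C)[C@@H]1CC(=O)C2=C(C(=O)C(OC)=C(C(C)C)C2=O)[C@@]1(C)CCC(=O)OC | intermediate
26 | methyl 3-[(1S,2S)-7-[(dichloroboranyl)oxy]-6-isopropyl-1-methyl-4,5,8-trioxo-2-(prop-1-en-2-yl)-1,2,3,4,5,8-hexahydronaphthalen-1-yl]propanoate | C=C(C)[C@@H]1CC(=O)C2=C(C(=O)C(OB(Cl)Cl)=C(C(C)C)C2=O)[C@@]1(C)CCC(=O)OC | intermediate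
27 | methyl 3-[(1S,2S)-7-hydroxy-6-isopropyl-1-methyl-4,5,8-trioxo-2-(prop-1-en-2-yl)-1,2,3,4,5,8-hexahydronaphthalen-1-yl]propanoate (5S,10S in abietane numbering) | C=C(C)[C@@H]1CC(=O)C2=C(C(=O)C(O)=C(C(C)C)C2=O)[C@@]1(C)CCC(=O)OC | target

**Step count**

Total: 18 steps. Longest linear sequence: 15 steps (steps 1–5 and 9–18); the alkenyl fragment (steps 6–8) joins at step 9.

**Steps most likely to fail**

Step 10 (key step). Insertion into the hindered trisubstituted alkene may be slow, so that hydrodebromination of the aryl bromide takes over. Facial selectivity may be eroded, or the base may cost the C5 configuration or move the C10=C1 double bond into conjugation with the ester. Fallback: set out from 15 and form the same C9–C10 bond by a 6-exo aryl radical cyclisation (Bu3SnH, AIBN, benzene, 80 °C, slow addition). The same allylic strain should steer the radical addition, and the C1 radical is reduced in the flask, which gives benzyl (1S,2R)-1-[3-[(tert-butyldimethylsilyl)oxy]propyl]-6-isopropyl-5,7,8-trimethoxy-1-methyl-4-oxo-1,2,3,4-tetrahydronaphthalene-2-carboxylate F1. Hydrogenolysis of the benzyl ester (H2, Pd/C, EtOAc) comes back to the route at 17.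

Step 9. Transmetalation and insertion of the doubly substituted alkenyl group may be sluggish, so that protodeboronation wins. Enantioselectivity may be low or of the wrong sense, or the alkene geometry may drift. Fallback: set out from enone 8 and alkenyllithium 12 (made from 11 as in step 8). Transmetalation with CuI (0.5 equiv, Et2O, −40 °C) gives lithium bis[(Z)-5-[(tert-butyldimethylsilyl)oxy]pent-2-en-2-yl]cuprate F2, which adds at −78 °C to 8 beta to the ketone and gives 15 as the racemate. Preparative chromatography on a chiral stationary phase separates 15 from its enantiomer, benzyl (2S,3Z)-2-[2-(2-bromo-5-isopropyl-3,4,6-trimethoxyphenyl)-2-oxoethyl]-6-[(tert-butyldimethylsilyl)oxy]-3-methylhex-3-enoate F3, and the route is rejoined at 15.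

Step 13. Chemoselectivity between the two ketones may be lost (attack at C7, or incomplete conversion of the hindered C4 ketone that forces harsher conditions and enolisation toward C5). Fallback: set out from 17 and take the C7 ketone out of play first.
- NaBH4 (MeOH, 0 °C to rt) reduces only the aryl ketone and gives (1S,2R)-1-[3-[(tert-butyldimethylsilyl)oxy]propyl]-4-hydroxy-6-isopropyl-5,7,8-trimethoxy-1-methyl-1,2,3,4-tetrahydronaphthalene-2-carboxylic acid F4 (both C4 epimers).
- MeLi (4 equiv, THF, 0 °C, inverse quench) converts the carboxylate into the methyl ketone 1-[(1S,2R)-1-[3-[(tert-butyldimethylsilyl)oxy]propyl]-4-hydroxy-6-isopropyl-5,7,8-trimethoxy-1-methyl-1,2,3,4-tetrahydronaphthalen-2-yl]ethan-1-one F5.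
- Wittig methylenation (Ph3P=CH2, now usable in larger excess at lower temperature because no second ketone is present) gives (3S,4S)-4-[3-[(tert-butyldimethylsilyl)oxy]propyl]-7-isopropyl-5,6,8-trimethoxy-4-methyl-3-(prop-1-en-2-yl)-1,2,3,4-tetrahydronaphthalen-1-ol F6.
- Dess–Martin oxidation of the benzylic alcohol comes back to the route at 20.

**Further compounds**

F1 | step 10 | benzyl (1S,2R)-1-[3-[(tert-butyldimethylsilyl)oxy]propyl]-6-isopropyl-5,7,8-trimethoxy-1-methyl-4-oxo-1,2,3,4-tetrahydronaphthalene-2-carboxylate | CC(C)c1c(OC)c(OC)c2c(c1OC)C(=O)C[C@@H](C(=O)OCc1ccccc1)[C@]2(C)CCCO[Si](C)(C)C(C)(C)C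
F2 | step 9 | lithium bis[(Z)-5-[(tert-butyldimethylsilyl)oxy]pent-2-en-2-yl]cuprate | [Li+].C/C(=C/CCO[Si](C)(C)C(C)(C)C)[Cu-]/C(C)=C\CCO[Si](C)(C)C(C)(C)C
F3 | step 9 | benzyl (2S,3Z)-2-[2-(2-bromo-5-isopropyl-3,4,6-trimethoxyphenyl)-2-oxoethyl]-6-[(tert-butyldimethylsilyl)oxy]-3-methylhex-3-enoate | CC(C)c1c(OC)c(OC)c(Br)c(c1OC)C(=O)C[C@H](C(=O)OCc1ccccc1)/C(C)=C\CCO[Si](C)(C)C(C)(C)C
F4 | step 13 | (1S,2R)-1-[3-[(tert-butyldimethylsilyl)oxy]propyl]-4-hydroxy-6-isopropyl-5,7,8-trimethoxy-1-methyl-1,2,3,4-tetrahydronaphthalene-2-carboxylic acid (both C4 epimers) | CC(C)c1c(OC)c(OC)c2c(c1OC)C(O)C[C@@H](C(=O)O)[C@]2(C)CCCO[Si](C)(C)C(C)(C)C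
F5 | step 13 | 1-[(1S,2R)-1-[3-[(tert-butyldimethylsilyl)oxy]propyl]-4-hydroxy-6-isopropyl-5,7,8-trimethoxy-1-methyl-1,2,3,4-tetrahydronaphthalen-2-yl]ethan-1-one (both C4 epimers) | CC(C)c1c(OC)c(OC)c2c(c1OC)C(O)C[C@@H](C(C)=O)[C@]2(C)CCCO[Si](C)(C)C(C)(C)C
F6 | step 13 | (3S,4S)-4-[3-[(tert-butyldimethylsilyl)oxy]propyl]-7-isopropyl-5,6,8-trimethoxy-4-methyl-3-(prop-1-en-2-yl)-1,2,3,4-tetrahydronaphthalen-1-ol (both C1 epimers) | C=C(C)[C@@H]1CC(O)c2c(OC)c(C(C)C)c(OC)c(OC)c2[C@@]1(C)CCCO[Si](C)(C)C(C)(C)C
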